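**Strategy**

Everything rests on opening the isocoumarin lactone across C4–C3 and O2–C1. The pyranone ring (C1, O2, C3, C4) is fused to ring A, an orsellinate whose ester carbon is C1 and whose methyl carbon is C4; this ortho ester/methyl pair is what the key step exploits. A lateral benzylic anion at that methyl is acylated by N-methoxy-N-methylhexanamide, which brings C3 with its pentyl chain, and the enol oxygen of the new ketone closes on the ester, so one operation forms two bonds and the ring. The precursor is the complete tri-O-benzyl diaryl ether with ring B as a free acid, ring B having been built on the ring A phenol oxygen by Diels–Alder benzannulation.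

Key step: step 9

Remark on the chemistry: the target has no stereocentre (5 is a mixture of double-bond isomers and 8 a diastereomer mixture, both erased on aromatisation). Three choices are deliberate: the diene is made by soft enolisation so no amide base meets the ring A methyl early, the ring B acid is unveiled from an allyl ester under neutral conditions, and the benzyl ethers are removed by a Lewis acid because hydrogen over a palladium catalyst would also threaten the styrene-like C3=C4 bond.

**Route**

Step 1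
Reactants: 1 methyl orsellinate (methyl 2,4-dihydroxy-6-methylbenzoate)
Product: 2 methyl 4-(benzyloxy)-2-hydroxy-6-methylbenzoate
Conditions: BnBr (1.05 equiv), K2CO3, acetone, reflux
Reagents that add atoms: benzyl bromide, BrCc1ccccc1
Why: Williamson ether synthesis; the 4-OH is the more acidic and unhindered phenol while the 2-OH is held in a hydrogen bond by the ester carbonyl, so one equivalent of benzyl bromide should alkylate O4 only.

Step 2
Reactants: 2 methyl 4-(benzyloxy)-2-hydroxy-6-methylbenzoate; 3 methyl 4-chloroacetoacetate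
Product: 4 methyl 4-(benzyloxy)-2-(4-methoxy-2,4-dioxobutoxy)-6-methylbenzoate
Conditions: NaH (2.1 equiv), THF–DMF, 0 °C; then 3, 0 → 40 °C; dilute HCl work-up
Reagents that add atoms: none
Why: Williamson-type SN2 displacement of the α-keto chloride by the sodium phenoxide of 2; the second equivalent of NaH holds the β-keto ester as its enolate, which suppresses self-alkylation of 3 and Dieckmann-type closure onto the ring A ester.

Step 3
Reactants: 4 methyl 4-(benzyloxy)-2-(4-methoxy-2,4-dioxobutoxy)-6-methylbenzoate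
Product: 5 methyl 4-(benzyloxy)-2-{[4-methoxy-2,4-bis(trimethylsilyloxy)buta-1,3-dien-1-yl]oxy}-6-methylbenzoate
Conditions: Me3SiOTf (2.3 equiv), Et3N (2.6 equiv), Et2O, 0 °C → rt; salt layer removed, used crude
Reagents that add atoms: trimethylsilyl trifluoromethanesulfonate, C[Si](C)(C)OS(=O)(=O)C(F)(F)F
Why: Soft enolisation with double O-silylation of a β-keto ester gives the 1,3-bis(silyloxy)diene; the γ-CH2 is activated by both the ketone and the aryloxy group, and the amine base is far too weak to metalate the ring A methyl.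

Step 4
Reactants: 6 oct-2-ynoic acid
Product: 7 prop-2-en-1-yl oct-2-ynoate (allyl oct-2-ynoate)
Conditions: allyl bromide, K2CO3, DMF, rt
Reagents that add atoms: allyl bromide, C=CCBr
Why: SN2 O-alkylation of the potassium carboxylate; the allyl ester survives the cycloaddition and the benzylation and can later be removed without acid or hydroxide.

Step 5
Reactants: 5 the bis(silyloxy)diene; 7 prop-2-en-1-yl oct-2-ynoate
Product: 9 prop-2-en-1-yl 3-[5-(benzyloxy)-2-(methoxycarbonyl)-3-methylphenoxy]-4,6-dihydroxy-2-pentylbenzoate, via cyclohexa-1,4-diene cycloadduct 8 (not isolated)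
Conditions: PhMe, 110 °C, sealed tube; then 1 M HCl, THF, rt
Reagents that add atoms: none
Why: Normal-demand Diels–Alder reaction of an electron-rich bis(silyloxy)diene with an acetylenic ester followed by aromatisation; the nucleophilic aryloxy-bearing diene terminus should bond to the pentyl-bearing β-carbon of the ynoate and the ketene-acetal carbon to the α-carbon, loss of methanol from 8 aromatises the ring and dilute acid removes both silyl groups, which sets ester, pentyl, aryloxy, OH, H and OH around ring B in the required order.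

Step 6
Reactants: 9 prop-2-en-1-yl 3-[5-(benzyloxy)-2-(methoxycarbonyl)-3-methylphenoxy]-4,6-dihydroxy-2-pentylbenzoate
Product: 10 prop-2-en-1-yl 4,6-bis(benzyloxy)-3-[5-(benzyloxy)-2-(methoxycarbonyl)-3-methylphenoxy]-2-pentylbenzoate
Conditions: BnBr (2.6 equiv), K2CO3, DMF, 60 °C
Reagents that add atoms: benzyl bromide, BrCc1ccccc1
Why: Double Williamson etherification; warm DMF is chosen for the 6-OH that is hydrogen-bonded to the neighbouring ester, and the allyl and methyl esters are inert to K2CO3.

Step 7
Reactants: 10 prop-2-en-1-yl 4,6-bis(benzyloxy)-3-[5-(benzyloxy)-2-(methoxycarbonyl)-3-methylphenoxy]-2-pentylbenzoate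
Product: 11 4,6-bis(benzyloxy)-3-[5-(benzyloxy)-2-(methoxycarbonyl)-3-methylphenoxy]-2-pentylbenzoic acid
Conditions: Pd(PPh3)4 (3 mol%), morpholine (5 equiv), THF, rt; dilute citric acid work-up
Reagents that add atoms: none
Why: Tsuji–Trost deallylation; zerovalent palladium ionises the allyl ester to a π-allyl complex that morpholine captures, so the hindered, electron-rich ring B acid is freed under neutral conditions and the methyl ester and benzyl ethers are untouched.

Step 8
Reactants: 12 hexanoyl chloride
Product: 13 N-methoxy-N-methylhexanamide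
Conditions: MeNH(OMe)·HCl, K2CO3, H2O–EtOAc, 0 °C → rt
Reagents that add atoms: N,O-dimethylhydroxylamine hydrochloride, CNOC.Cl
Why: Schotten–Baumann N-acylation of the hydroxylamine by the acid chloride under biphasic carbonate conditions.

Step 9
Reactants: 11 4,6-bis(benzyloxy)-3-[5-(benzyloxy)-2-(methoxycarbonyl)-3-methylphenoxy]-2-pentylbenzoic acid; 13 N-methoxy-N-methylhexanamide
Product: 15 4,6-bis(benzyloxy)-3-{[6-(benzyloxy)-1-oxo-3-pentyl-1H-isochromen-8-yl]oxy}-2-pentylbenzoic acid, via 2-oxoheptyl keto ester 14 (not isolated)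
Conditions: LiN(iPr)2 (2.3 equiv), THF, −78 °C; 13 (1.6 equiv), −78 → −30 °C; 1 M HCl; then TsOH·H2O (0.2 equiv), PhMe, 70 °C, 5 Å sieves
Reagents that add atoms: none
Why: The first equivalent of base makes the ring B lithium carboxylate and the second removes a proton from the ring A methyl, giving an ester-stabilised benzylic anion that adds to the amide carbonyl to form a chelated N,O-tetrahedral adduct that cannot over-add; aqueous acid releases benzyl ketone 14 (C4–C3 bond). Catalytic TsOH then lets the arene-conjugated enol oxygen attack the neighbouring methyl ester with loss of methanol, a 6-exo-trig O-acylation that forms O2–C1 and closes the pyranone ring. The closest known reactions are lateral lithiation–acylation of ortho-toluates with N-methoxy-N-methylamides and acid-promoted enol lactonisation of 2-(2-oxoalkyl)benzoates to 3-substituted isocoumarins. No stereocentre is formed. Site selectivity of deprotonation is secured because the primary methyl ortho to the ring A ester is kinetically far more acidic than the ring B pentyl CH2, which is secondary, flanked by two ortho substituents and next to an already anionic carboxylate. O- over C-closure is secured by closing under mild acid, where the Claisen-type C-acylation to a naphthalenediol (which needs the alkyl-side enolate) should not arise and the temperature stays below that at which the ring B acid could lose CO2.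

Step 10
Reactants: 15 4,6-bis(benzyloxy)-3-{[6-(benzyloxy)-1-oxo-3-pentyl-1H-isochromen-8-yl]oxy}-2-pentylbenzoic acid
Product: 16 4,6-dihydroxy-3-[(6-hydroxy-1-oxo-3-pentyl-1H-isochromen-8-yl)oxy]-2-pentylbenzoic acid
Conditions: BCl3 (6 equiv), pentamethylbenzene (9 equiv), CH2Cl2, −78 °C; MeOH then H2O quench, cold work-up
Reagents that add atoms: none
Why: Lewis-acid cleavage of the three aryl benzyl ethers with pentamethylbenzene as a non-basic benzyl-cation scavenger (Friedel–Crafts capture); at −78 °C the lactone, the diaryl ether, the C3=C4 double bond and the free carboxyl group should all be kept, and no hydrogen is used.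

**Compound list**

1 | methyl orsellinate (methyl 2,4-dihydroxy-6-methylbenzoate) | COC(=O)c1c(C)cc(O)cc1O | starting material
2 | methyl 4-(benzyloxy)-2-hydroxy-6-methylbenzoate | COC(=O)c1c(C)cc(OCc2ccccc2)cc1O | intermediate
3 | methyl 4-chloroacetoacetate (methyl 4-chloro-3-oxobutanoate) | COC(=O)CC(=O)CCl | starting material
4 | methyl 4-(benzyloxy)-2-(4-methoxy-2,4-dioxobutoxy)-6-methylbenzoate | COC(=O)CC(=O)COc1cc(OCc2ccccc2)cc(C)c1C(=O)OC | intermediate
5 | methyl 4-(benzyloxy)-2-{[4-methoxy-2,4-bis(trimethylsilyloxy)buta-1,3-dien-1-yl]oxy}-6-methylbenzoate (mixture of double-bond isomers) | COC(O[Si](C)(C)C)=CC(O[Si](C)(C)C)=COc1cc(OCc2ccccc2)cc(C)c1C(=O)OC | intermediate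
6 | oct-2-ynoic acid | CCCCCC#CC(=O)O | starting material
7 | prop-2-en-1-yl oct-2-ynoate | CCCCCC#CC(=O)OCC=C | intermediate
8 | prop-2-en-1-yl 3-[5-(benzyloxy)-2-(methoxycarbonyl)-3-methylphenoxy]-6-methoxy-2-pentyl-4,6-bis(trimethylsilyloxy)cyclohexa-1,4-diene-1-carboxylate (diastereomer mixture, not isolated) | CCCCCC1=C(C(=O)OCC=C)C(OC)(O[Si](C)(C)C)C=C(O[Si](C)(C)C)C1Oc1cc(OCc2ccccc2)cc(C)c1C(=O)OC | intermediate
9 | prop-2-en-1-yl 3-[5-(benzyloxy)-2-(methoxycarbonyl)-3-methylphenoxy]-4,6-dihydroxy-2-pentylbenzoate | CCCCCc1c(C(=O)OCC=C)c(O)cc(O)c1Oc1cc(OCc2ccccc2)cc(C)c1C(=O)OC | intermediate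
10 | prop-2-en-1-yl 4,6-bis(benzyloxy)-3-[5-(benzyloxy)-2-(methoxycarbonyl)-3-methylphenoxy]-2-pentylbenzoate | CCCCCc1c(C(=O)OCC=C)c(OCc2ccccc2)cc(OCc2ccccc2)c1Oc1cc(OCc2ccccc2)cc(C)c1C(=O)OC | intermediate
11 | 4,6-bis(benzyloxy)-3-[5-(benzyloxy)-2-(methoxycarbonyl)-3-methylphenoxy]-2-pentylbenzoic acid | COC(=O)c1c(C)cc(OCc2ccccc2)cc1Oc1c(OCc2ccccc2)cc(OCc2ccccc2)c(C(=O)O)c1CCCCC | intermediate
12 | hexanoyl chloride | CCCCCC(Cl)=O | starting material
13 | N-methoxy-N-methylhexanamide | CCCCCC(=O)N(C)OC | intermediate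
14 | 4,6-bis(benzyloxy)-3-[5-(benzyloxy)-2-(methoxycarbonyl)-3-(2-oxoheptyl)phenoxy]-2-pentylbenzoic acid (not isolated) | CCCCCC(=O)Cc1cc(OCc2ccccc2)cc(Oc2c(OCc3ccccc3)cc(OCc3ccccc3)c(C(=O)O)c2CCCCC)c1C(=O)OC | intermediate
15 | 4,6-bis(benzyloxy)-3-{[6-(benzyloxy)-1-oxo-3-pentyl-1H-isochromen-8-yl]oxy}-2-pentylbenzoic acid | CCCCCc1cc2cc(OCc3ccccc3)cc(Oc3c(OCc4ccccc4)cc(OCc4ccccc4)c(C(=O)O)c3CCCCC)c2c(=O)o1 | intermediate
16 | 4,6-dihydroxy-3-[(6-hydroxy-1-oxo-3-pentyl-1H-isochromen-8-yl)oxy]-2-pentylbenzoic acid | CCCCCc1cc2cc(O)cc(Oc3c(O)cc(O)c(C(=O)O)c3CCCCC)c2c(=O)o1 | target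

**Count and risks**

Total step count: 10. Longest linear sequence: 8 steps (steps 1, 2, 3, 5, 6, 7, 9, 10).

Step 9 (key step). The benzylic anion may be quenched by proton transfer from the α-CH2 of amide 13 faster than it adds to the carbonyl, so that acylation stalls and 11 is returned. Fallback, setting out from 11 and coming back at 14: the dianion of 11 (LiN(iPr)2, THF, −78 °C) is trapped with hexanal, a much better electrophile, and quenched at −78 °C with AcOH before the alkoxide can close to a dihydroisocoumarin. This should give racemic 4,6-bis(benzyloxy)-3-[5-(benzyloxy)-3-(2-hydroxyheptyl)-2-(methoxycarbonyl)phenoxy]-2-pentylbenzoic acid F1. Dess–Martin oxidation in CH2Cl2 then gives keto ester 14, this time isolated, which is closed to 15 with TsOH as in the second stage of step 9.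

Step 5. Thermal decay of the diene (silyl migration, hydrolysis, oligomerisation) may outpace cycloaddition to a β-alkyl ynoate of modest dienophilicity. Fallback, setting out from 5 and coming back at 11: the more electrophilic oct-2-ynal (CCCCCC#CC=O) is used in PhMe at 60 °C with the same regiochemical logic. It should give 3-[5-(benzyloxy)-2-(methoxycarbonyl)-3-methylphenoxy]-6-methoxy-2-pentyl-4,6-bis(trimethylsilyloxy)cyclohexa-1,4-diene-1-carbaldehyde F2, which dilute HCl converts into methyl 4-(benzyloxy)-2-(3-formyl-4,6-dihydroxy-2-pentylphenoxy)-6-methylbenzoate F3. Benzylation (BnBr, K2CO3, DMF, 60 °C) gives methyl 4-(benzyloxy)-2-[4,6-bis(benzyloxy)-3-formyl-2-pentylphenoxy]-6-methylbenzoate F4. Pinnick oxidation (NaClO2, NaH2PO4, excess 2-methylbut-2-ene, t-BuOH–H2O) then delivers acid 11 directly, without 9 and 10.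

Step 2. Self-condensation of the chloro keto ester enolate may outrun O-alkylation by the hindered, chelated phenoxide. Fallback, setting out from 2 and coming back at 4: phenol 2 is alkylated with tert-butyl bromoacetate (K2CO3, DMF) to give methyl 4-(benzyloxy)-2-(2-tert-butoxy-2-oxoethoxy)-6-methylbenzoate F5. CF3CO2H in CH2Cl2 frees [5-(benzyloxy)-2-(methoxycarbonyl)-3-methylphenoxy]acetic acid F6. Coupling with 2,2-dimethyl-1,3-dioxane-4,6-dione (EDC·HCl, DMAP, CH2Cl2) gives methyl 4-(benzyloxy)-2-[2-(2,2-dimethyl-4,6-dioxo-1,3-dioxan-5-ylidene)-2-hydroxyethoxy]-6-methylbenzoate F7. Refluxing MeOH opens this acyl dioxanedione to β-keto ester 4.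

**Further compounds**

F1 | step 9 | 4,6-bis(benzyloxy)-3-[5-(benzyloxy)-3-(2-hydroxyheptyl)-2-(methoxycarbonyl)phenoxy]-2-pentylbenzoic acid (racemic) | CCCCCC(O)Cc1cc(OCc2ccccc2)cc(Oc2c(OCc3ccccc3)cc(OCc3ccccc3)c(C(=O)O)c2CCCCC)c1C(=O)OC
F2 | step 5 | 3-[5-(benzyloxy)-2-(methoxycarbonyl)-3-methylphenoxy]-6-methoxy-2-pentyl-4,6-bis(trimethylsilyloxy)cyclohexa-1,4-diene-1-carbaldehyde (diastereomer mixture) | CCCCCC1=C(C=O)C(OC)(O[Si](C)(C)C)C=C(O[Si](C)(C)C)C1Oc1cc(OCc2ccccc2)cc(C)c1C(=O)OC
F3 | step 5 | methyl 4-(benzyloxy)-2-(3-formyl-4,6-dihydroxy-2-pentylphenoxy)-6-methylbenzoate | CCCCCc1c(C=O)c(O)cc(O)c1Oc1cc(OCc2ccccc2)cc(C)c1C(=O)OC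
F4 | step 5 | methyl 4-(benzyloxy)-2-[4,6-bis(benzyloxy)-3-formyl-2-pentylphenoxy]-6-methylbenzoate | CCCCCc1c(C=O)c(OCc2ccccc2)cc(OCc2ccccc2)c1Oc1cc(OCc2ccccc2)cc(C)c1C(=O)OC
F5 | step 2 | methyl 4-(benzyloxy)-2-(2-tert-butoxy-2-oxoethoxy)-6-methylbenzoate | COC(=O)c1c(C)cc(OCc2ccccc2)cc1OCC(=O)OC(C)(C)C
F6 | step 2 | [5-(benzyloxy)-2-(methoxycarbonyl)-3-methylphenoxy]acetic acid | COC(=O)c1c(C)cc(OCc2ccccc2)cc1OCC(=O)O
F7 | step 2 | methyl 4-(benzyloxy)-2-[2-(2,2-dimethyl-4,6-dioxo-1,3-dioxan-5-ylidene)-2-hydroxyethoxy]-6-methylbenzoate | COC(=O)c1c(C)cc(OCc2ccccc2)cc1OCC(O)=C1C(=O)OC(C)(C)OC1=O
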